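## The problem

Target 26 is the 3-hydroxy-4-methoxybenzoate of a cis-fused bicyclo[5.3.0]decene diol. The core is numbered as follows: five-membered ring C1(CH3)–C2–C3–C4(OH)(i-Pr)–C5(H); seven-membered ring C5–C6(O-acyl)–C7=C8(CH3)–C9–C10–C1. Four contiguous stereocentres must be set: quaternary C1, the tertiary carbinol C4, C5 and the allylic C6, with absolute configuration (1R,4R,5S,6R) in this numbering. The angular methyl group and H5 are cis, the C4 hydroxyl is trans to H5, and the C6 oxygen lies on the side of the C5–C4 bond. C5 is the pivot: through a short tether on C4 it can dictate C1, and through the shape of the cis-fused bicycle it can dictate C6. C4 and C5 have to be created together in an intermolecular C–C bond formation, which is also where the absolute configuration must be secured. The allylic ester (ionisation, hydrogenolysis) and the free phenol must come late. The tertiary alcohol is β to C6 and invites retro-aldol cleavage while C6 is a ketone, and the trisubstituted C7=C8 olefin must survive every reduction. The feature that opens the route is the C1–C2 bond: C2 can be the terminus of a cis-alkenyl unit C3=C2 hung on C4, and C1 the methyl-bearing carbon of a C1=C10 ring olefin. The tether is so short that C2 can reach C1 only on the face that carries the C5–C4 bond, and palladium is left on C10, where only the C9 hydrogens are available for elimination.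

## Retrosynthesis

**Ester and phenol.** The C6–O acyl bond of 26 is cut last, through silyl-protected ester 25, to diol 21 and 3-(tert-butyldimethylsilyloxy)-4-methoxybenzoic acid 24 (from isovanillic acid 22). A silyl ether is chosen for the phenol because fluoride removes it without touching the allylic ester; a benzyl ether would call for hydrogenolysis next to an allylic C–O bond and an olefin. The forward reaction only has to distinguish a secondary from a tertiary hydroxyl.

**Absolute configuration.** Diol 21 is traced to racemic diol 18 through the diastereomeric ester 20 formed with (S)-O-methylmandelic acid 19. The C4/C5 pair arises from two achiral partners, and no dependable enantioselective addition of a ketone dienolate to an unactivated alkynyl ketone is at hand. A classical resolution on the C6 hydroxyl is therefore preferred to an untested chiral reagent. It costs two steps and half of the material, and asks only for separable diastereomers and a clean transesterification.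

**C6 carbinol.** Diol 18 comes from enone 16 by 1,2-reduction and loss of the silyl group (silyl ether 17 is not isolated). Cutting the C6–H bond here, rather than carrying an alcohol through the sequence, keeps C6 as a ketone for the enolate chemistry and for the chemoselective hydrogenation. The forward step needs hydride delivery from the convex face of the bicycle.

**Olefin adjustment.** Enone 16 comes from trienone 15 by saturating C2=C3 and C9=C10. No stereocentre is involved. The reaction must tell two cis-disubstituted olefins from the trisubstituted, conjugated C7=C8 olefin.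

**C1–C2 bond (key cut).** Trienone 15 is opened at C1–C2 to (Z)-alkenyl iodide 14, a monocyclic cycloheptadienone with only two stereocentres. Against a cut at C1–C5 or C1–C10, this one lets the existing C5 centre set the quaternary carbon intramolecularly and needs no preformed cyclopentane. The forward reaction is a 5-exo Heck cyclisation onto the methyl-bearing carbon of a trisubstituted ring olefin.

**Alkenyl iodide.** Iodide 14 is simplified to iodoalkyne 13 and further to the C-silyl alkyne 12, the O-silyl ether of aldol adduct 11. The alkyne is the robust form of the two-carbon unit during the aldol step; iododesilylation and cis-reduction are both mild enough for a β,γ-unsaturated ketone.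

**C4–C5 bond.** Adduct 11 is cut between C4 and C5 into dienone 6 and ynone 9. The symmetry of 6 means that γ-deprotonation on either side gives the same trienolate 10. Attack through the α-carbon puts the ring olefin exactly at C1=C10, where the key step needs it. The forward reaction must be α-selective and must set C4 relative to C5 in one closed transition state.

**Ynone.** Ynone 9 is cut at the acyl–alkynyl bond into isobutyryl chloride 7 and ethynyltrimethylsilane 8.

**Dienone.** Dienone 6 has a carbonyl flanked by two CH=C(CH3) units joined by CH2CH2. This is the pattern left when water is lost from the saturated (4+3) adduct 5 of 2,5-dimethylfuran 1 and an oxyallyl cation. Adduct 5 comes from bicyclic enone 4, which comes from 1 and 1,1,3-trichloroacetone 2 by way of dichloro adduct 3. The furan supplies both methyl-bearing carbons, and the bridging oxygen is β to the ketone on both sides.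

## Roads not taken

Alternative 1: The C1–C5 and C9–C10 bonds are cut together. The forward step is a (5+2) cycloaddition of the open-chain siloxy-vinylcyclopropane A1, which carries a tethered methallyl group, under [Rh(CO)2Cl]2 catalysis; it gives the bicyclic silyl enol ether A2. Its merits are real: both rings, the quaternary C1 and C5 arise in one catalytic step from a linear compound, and the C4 carbinol of A1 can be set by an asymmetric ketone reduction, so the absolute configuration is available without a resolution. In ring construction and in enantiocontrol this road is better than the chosen one. Its weak points lie after the key step. A2 has no isopropyl group, so C4 must be deprotected, oxidised and attacked by an isopropyl nucleophile next to the ring fusion, where enolisation and reduction compete and C5 becomes epimerisable. C4 and C6 are then both at the ketone level unless one is parked first. The 1,1-disubstituted alkene must form a quaternary carbon, the slow class of two-carbon partner. The methyl group on the cyclopropane raises a question of which C–C bond is cleaved. Against this the chosen plan sets a C4 that arrives fully substituted, with its configuration relative to C5 fixed in the aldol step.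

Alternative 2: The C1–C10 bond is cut. The forward step is the thermal Cope rearrangement of the cis-divinylcyclopropane A3 (a 1-siloxy-1-cyclopentenyl-2-methyl-2-vinylcyclopropane), which opens the three-membered ring and gives the bicyclic 1,4-diene A4. The rearrangement is stereospecific, metal-free and driven by ring strain, and it has none of the base or hydride-migration problems of a Heck reaction; in the making of C1 alone it is the more elegant step. For this target it leaves too much to do. A4 carries one stereocentre only, C5 is trigonal, the ring olefin sits at C8=C9, and C4 is a masked ketone that still needs the isopropyl group. Unveiling C4 and C6 together would produce a 1,3-diketone with a labile C5. A3 itself needs a fully substituted siloxycyclopropane of defined relative and absolute configuration. The chosen plan enters its key step with C4 and C5 already in place.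

Alternative 3: The C6–C7 bond is cut. The forward step is a Nozaki–Hiyama–Kishi closure (CrCl2, catalytic NiCl2) of the (Z)-iodoalkenyl cyclopentanecarbaldehyde A5 to the bicyclic allylic alcohol A6. A6 is the triethylsilyl analogue of intermediate 17, so this road has the better endgame: no hydrogenation selectivity to solve, no reduction at C6, and three steps to the target. Its cost is moved to the front. A5 is a cyclopentane with the quaternary C1, the tertiary carbinol C4 and an epimerisable formyl-bearing C5 already in place, and a trisubstituted (Z)-alkenyl iodide must be built on the side chain. The seven-membered ring closes under high dilution with a C6 configuration fixed only by the conformation of the closing chain. The chosen plan builds the same stereotriad in two C–C bond formations on a preformed seven-membered ring, and gives up the shorter endgame for that.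

Key step: step 9

Assumption: compounds 11–18 are racemic and are named and drawn as the enantiomer that is carried on to 26; the two O-methylmandelates of step 12 are taken to be separable on silica gel, as is usual for such esters of secondary alcohols.

## Route

Step 1
Reactants: 1 2,5-dimethylfuran; 2 1,1,3-trichloroacetone
Product: 4 meso-1,5-dimethyl-8-oxabicyclo[3.2.1]oct-6-en-3-one, via dichloro cycloadduct 3 (not isolated)
Conditions: Et3N, CF3CH2OH, 0 °C → rt; then Zn–Cu couple, NH4Cl, MeOH, rt
Reagents that add atoms: none
Why: Oxyallyl cation (4+3) cycloaddition: Et3N removes HCl from 2 in the ionising, weakly nucleophilic solvent to give a chloro-stabilised 2-oxyallyl cation that adds across C2/C5 of the electron-rich furan, and Zn–Cu then removes both chlorines reductively. The bridged skeleton forces both methyl groups onto the bridgeheads, so 4 is a single meso compound.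

Step 2
Reactants: 4 meso-1,5-dimethyl-8-oxabicyclo[3.2.1]oct-6-en-3-one
Product: 5 meso-1,5-dimethyl-8-oxabicyclo[3.2.1]octan-3-one
Conditions: H2 (1 atm), Pd/C, EtOAc, rt
Reagents that add atoms: none
Why: Heterogeneous hydrogenation of a strained cis-disubstituted olefin; ketone and bridging ether are untouched and no stereocentre is created.

Step 3
Reactants: 5 meso-1,5-dimethyl-8-oxabicyclo[3.2.1]octan-3-one
Product: 6 3,6-dimethylcyclohepta-2,6-dien-1-one
Conditions: p-TsOH·H2O (cat.), toluene, reflux, Dean–Stark trap
Reagents that add atoms: none
Why: Both bridgehead C–O bonds are tertiary and β to the ketone, so acid opens the ether by β-elimination (retro-oxa-Michael) to a β-hydroxy enone that dehydrates in the same flask (aldol-type dehydration). Azeotropic removal of water makes the sequence irreversible, and conjugation directs both new olefins to the α,β-positions.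

Step 4
Reactants: 7 isobutyryl chloride; 8 ethynyltrimethylsilane
Product: 9 4-methyl-1-(trimethylsilyl)pent-1-yn-3-one
Conditions: PdCl2(PPh3)2 (2 mol %), CuI (4 mol %), Et3N, THF, rt
Reagents that add atoms: none
Why: Acyl Sonogashira coupling: the copper acetylide of 8 is acylated through an acylpalladium chloride. The silyl cap later keeps the ynone from acting as a Michael acceptor.

Step 5
Reactants: 6 3,6-dimethylcyclohepta-2,6-dien-1-one; 9 4-methyl-1-(trimethylsilyl)pent-1-yn-3-one
Product: 11 rac-(7R)-7-[(3R)-3-hydroxy-4-methyl-1-(trimethylsilyl)pent-1-yn-3-yl]-3,6-dimethylcyclohepta-2,5-dien-1-one, via lithium trienolate 10 (not isolated)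
Conditions: LiN(i-Pr)2, THF, −78 °C; then 9, −78 °C; AcOH, −78 °C
Reagents that add atoms: none
Why: Directed aldol addition of a lithium enolate to an alkynyl ketone: 6 has no α′-hydrogen, so the amide base removes a γ-hydrogen, and by symmetry either ring methylene gives the same trienolate 10, which attacks the ketone through its α-carbon C5 under kinetic control and so places the ring olefin at C1=C10. The ring enolate is necessarily E-configured; in a Zimmerman–Traxler chair with the isopropyl group equatorial and the slim alkynyl group axial it should give the (4R*,5R*) adduct. The silyl cap blocks conjugate addition and the cold acidic quench prevents retro-aldol cleavage.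

Step 6
Reactants: 11 rac-(7R)-7-[(3R)-3-hydroxy-4-methyl-1-(trimethylsilyl)pent-1-yn-3-yl]-3,6-dimethylcyclohepta-2,5-dien-1-one
Product: 12 rac-(7R)-3,6-dimethyl-7-[(3R)-4-methyl-1-(trimethylsilyl)-3-(trimethylsilyloxy)pent-1-yn-3-yl]cyclohepta-2,5-dien-1-one
Conditions: 1-(trimethylsilyl)imidazole, CH2Cl2, rt
Reagents that add atoms: 1-(trimethylsilyl)imidazole, C[Si](C)(C)n1ccnc1
Why: O-Silylation of a hindered tertiary alcohol with a neutral, highly reactive silyl donor; no base strong enough to enolise the β,γ-unsaturated ketone or to trigger retro-aldol cleavage is present.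

Step 7
Reactants: 12 rac-(7R)-3,6-dimethyl-7-[(3R)-4-methyl-1-(trimethylsilyl)-3-(trimethylsilyloxy)pent-1-yn-3-yl]cyclohepta-2,5-dien-1-one
Product: 13 rac-(7R)-7-[(3R)-1-iodo-4-methyl-3-(trimethylsilyloxy)pent-1-yn-3-yl]-3,6-dimethylcyclohepta-2,5-dien-1-one
Conditions: N-iodosuccinimide, AgNO3 (10 mol %), acetone, rt, dark
Reagents that add atoms: N-iodosuccinimide, O=C1CCC(=O)N1I
Why: Silver-catalysed iododesilylation of an alkynylsilane through a transient silver acetylide; the O-silyl ether and the olefins should not be attacked under these neutral conditions.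

Step 8
Reactants: 13 rac-(7R)-7-[(3R)-1-iodo-4-methyl-3-(trimethylsilyloxy)pent-1-yn-3-yl]-3,6-dimethylcyclohepta-2,5-dien-1-one
Product: 14 rac-(7R)-7-[(1Z,3R)-1-iodo-4-methyl-3-(trimethylsilyloxy)pent-1-en-3-yl]-3,6-dimethylcyclohepta-2,5-dien-1-one
Conditions: KO2CN=NCO2K, AcOH, pyridine, MeOH, 0 °C → rt
Reagents that add atoms: none
Why: Diimide, released from the azodicarboxylate by acetic acid, transfers two hydrogens in a concerted syn fashion to the iodoalkyne and gives the (Z)-iodoalkene. Trisubstituted and conjugated olefins react far more slowly and the C–I bond is not reduced.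

Step 9
Reactants: 14 rac-(7R)-7-[(1Z,3R)-1-iodo-4-methyl-3-(trimethylsilyloxy)pent-1-en-3-yl]-3,6-dimethylcyclohepta-2,5-dien-1-one
Product: 15 rac-(3S,3aR,8aR)-6,8a-dimethyl-3-(propan-2-yl)-3-(trimethylsilyloxy)-3a,8a-dihydroazulen-4(3H)-one
Conditions: Pd(OAc)2 (10 mol %), PPh3 (30 mol %), Ag2CO3 (2 equiv), MeCN, 80 °C
Reagents that add atoms: none
Why: Zerovalent palladium, formed from Pd(OAc)2 and PPh3, inserts into the C2–I bond with retention of the Z geometry, and Ag2CO3 removes iodide to give a cationic alkenylpalladium that binds the C1=C10 olefin. syn-Carbopalladation delivers C2 to the methyl-bearing C1 and palladium to C10, closing the cyclopentene in the 5-exo-trig mode. The alkylpalladium has no β-hydrogen on C1 and eliminates toward C9, which leaves C9=C10 in conjugation with C7=C8 and the C6 carbonyl. The closest known reaction type is the intramolecular Heck cyclisation of an alkenyl halide onto a trisubstituted cycloalkene with formation of a quaternary carbon. The new stereocentre C1 is controlled by C5: the tether C5–C4–C3=C2 can reach C1 only on the face that carries the C5–C4 bond, so the bicycle must be cis-fused. Three selectivities are needed. Insertion must go into C1=C10 and not into the enone, which the ring size secures (six-membered closure onto the α-carbon of the enone or seven-membered closure onto its β-carbon are both slower). The β,γ-unsaturated ketone must not reconjugate or epimerise at C5 before it cyclises, which is why an insoluble carbonate and no amine is used. The hydridopalladium species must not migrate olefins, which the silver salt prevents by fast removal of HI, while C2=C3 lies between two fully substituted carbons and cannot move.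

Step 10
Reactants: 15 rac-(3S,3aR,8aR)-6,8a-dimethyl-3-(propan-2-yl)-3-(trimethylsilyloxy)-3a,8a-dihydroazulen-4(3H)-one
Product: 16 rac-(3R,3aR,8aR)-6,8a-dimethyl-3-(propan-2-yl)-3-(trimethylsilyloxy)-2,3,3a,7,8,8a-hexahydroazulen-4(1H)-one
Conditions: H2 (1–4 atm), RhCl(PPh3)3 (15 mol %), benzene, rt
Reagents that add atoms: none
Why: Homogeneous hydrogenation with RhCl(PPh3)3 discriminates by substitution: the cis-disubstituted C2=C3 and C9=C10 olefins are reduced while the trisubstituted, carbonyl-conjugated C7=C8 olefin stays, as in the known γ,δ-reduction of linear dienones to enones. C2, C3, C9 and C10 all become CH2, so no stereocentre is created.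

Step 11
Reactants: 16 rac-(3R,3aR,8aR)-6,8a-dimethyl-3-(propan-2-yl)-3-(trimethylsilyloxy)-2,3,3a,7,8,8a-hexahydroazulen-4(1H)-one
Product: 18 rac-(3R,3aS,4R,8aR)-6,8a-dimethyl-3-(propan-2-yl)-1,2,3,3a,4,7,8,8a-octahydroazulene-3,4-diol, via silyl ether alcohol 17 (not isolated)
Conditions: NaBH4, CeCl3·7H2O, MeOH, −78 → −20 °C; then 10% aq. citric acid, rt
Reagents that add atoms: none
Why: Luche 1,2-reduction of the enone. In the cis-fused bicycle the concave face of C6 is shielded by C4 and its silyloxy group, so hydride should enter from the face of the angular H5 and methyl group and place the C6 hydroxyl cis to the C5–C4 bond. The silyl ether is kept on during the reduction to block that face and to exclude hydroxyl-directed delivery, and is then hydrolysed by the mild acid.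

Step 12
Reactants: 18 rac-(3R,3aS,4R,8aR)-6,8a-dimethyl-3-(propan-2-yl)-1,2,3,3a,4,7,8,8a-octahydroazulene-3,4-diol; 19 (2S)-2-methoxy-2-phenylacetic acid
Product: 20 (3R,3aS,4R,8aR)-3-hydroxy-6,8a-dimethyl-3-(propan-2-yl)-1,2,3,3a,4,7,8,8a-octahydroazulen-4-yl (2S)-2-methoxy-2-phenylacetate
Conditions: EDC·HCl, DMAP (cat.), CH2Cl2, 0 °C → rt; separation of the two diastereomers on silica gel
Reagents that add atoms: none
Why: Steglich esterification of the secondary allylic hydroxyl (the tertiary C4 hydroxyl does not acylate) with an enantiopure acid turns the racemate into two diastereomeric esters that are separated by chromatography. The diastereomer with the (1R,4R,5S,6R) core is carried on; its configuration is to be assigned from the shielding pattern of the mandelate phenyl group in the 1H NMR spectra of the two esters.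

Step 13
Reactants: 20 (3R,3aS,4R,8aR)-3-hydroxy-6,8a-dimethyl-3-(propan-2-yl)-1,2,3,3a,4,7,8,8a-octahydroazulen-4-yl (2S)-2-methoxy-2-phenylacetate
Product: 21 (3R,3aS,4R,8aR)-6,8a-dimethyl-3-(propan-2-yl)-1,2,3,3a,4,7,8,8a-octahydroazulene-3,4-diol
Conditions: K2CO3 (cat.), MeOH, rt
Reagents that add atoms: none
Why: Carbonate-catalysed transesterification with methanol removes the α-alkoxy-activated ester without touching any stereocentre and releases the diol as a single enantiomer.

Step 14
Reactants: 22 isovanillic acid (3-hydroxy-4-methoxybenzoic acid)
Product: 24 3-(tert-butyldimethylsilyloxy)-4-methoxybenzoic acid, via bis-silylated acid 23 (not isolated)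
Conditions: TBSCl, imidazole, DMF, rt; then AcOH, THF, H2O, rt
Reagents that add atoms: tert-butyldimethylsilyl chloride, CC(C)(C)[Si](C)(C)Cl
Why: Silylation of phenol and acid, then selective hydrolysis of the labile silyl ester under mild acid, which leaves the aryl silyl ether; the masked phenol cannot compete as a nucleophile in the esterification.

Step 15
Reactants: 21 (3R,3aS,4R,8aR)-6,8a-dimethyl-3-(propan-2-yl)-1,2,3,3a,4,7,8,8a-octahydroazulene-3,4-diol; 24 3-(tert-butyldimethylsilyloxy)-4-methoxybenzoic acid
Product: 25 (3R,3aS,4R,8aR)-3-hydroxy-6,8a-dimethyl-3-(propan-2-yl)-1,2,3,3a,4,7,8,8a-octahydroazulen-4-yl 3-(tert-butyldimethylsilyloxy)-4-methoxybenzoate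
Conditions: EDC·HCl, DMAP, CH2Cl2, rt
Reagents that add atoms: none
Why: Steglich esterification: the acylpyridinium derived from 24 acylates the secondary allylic C6 hydroxyl, while the tertiary C4 hydroxyl is too hindered to react. C6 keeps its configuration because its C–O bond is not broken.

Step 16
Reactants: 25 (3R,3aS,4R,8aR)-3-hydroxy-6,8a-dimethyl-3-(propan-2-yl)-1,2,3,3a,4,7,8,8a-octahydroazulen-4-yl 3-(tert-butyldimethylsilyloxy)-4-methoxybenzoate
Product: 26 (3R,3aS,4R,8aR)-3-hydroxy-6,8a-dimethyl-3-(propan-2-yl)-1,2,3,3a,4,7,8,8a-octahydroazulen-4-yl 3-hydroxy-4-methoxybenzoate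
Conditions: n-Bu4NF, AcOH, THF, 0 °C
Reagents that add atoms: none
Why: Fluoride cleaves the aryl silyl ether quickly at 0 °C; buffering with acetic acid keeps the phenoxide from forming, so the allylic ester and the tertiary alcohol should be untouched.

## Compound list

1 | 2,5-dimethylfuran | Cc1ccc(C)o1 | starting material
2 | 1,1,3-trichloroacetone (1,1,3-trichloropropan-2-one) | ClCC(=O)C(Cl)Cl | starting material
3 | 2,4-dichloro-1,5-dimethyl-8-oxabicyclo[3.2.1]oct-6-en-3-one (mixture of stereoisomers at C2 and C4) | CC12C=CC(C)(O1)C(Cl)C(=O)C2Cl | intermediate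
4 | meso-1,5-dimethyl-8-oxabicyclo[3.2.1]oct-6-en-3-one | C[C@]12C=C[C@](C)(O1)CC(=O)C2 | intermediate
5 | meso-1,5-dimethyl-8-oxabicyclo[3.2.1]octan-3-one | C[C@]12CC[C@](C)(O1)CC(=O)C2 | intermediate
6 | 3,6-dimethylcyclohepta-2,6-dien-1-one | O=C1C=C(C)CCC(C)=C1 | intermediate
7 | isobutyryl chloride | CC(C)C(Cl)=O | starting material
8 | ethynyltrimethylsilane | C#C[Si](C)(C)C | starting material
9 | 4-methyl-1-(trimethylsilyl)pent-1-yn-3-one | CC(C)C(=O)C#C[Si](C)(C)C | intermediate
10 | lithium 3,6-dimethylcyclohepta-1,3,6-trien-1-olate | [Li+].[O-]C1=CC(C)=CCC(C)=C1 | intermediate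
11 | rac-(7R)-7-[(3R)-3-hydroxy-4-methyl-1-(trimethylsilyl)pent-1-yn-3-yl]-3,6-dimethylcyclohepta-2,5-dien-1-one | O=C1C=C(C)CC=C(C)[C@@H]1[C@](O)(C(C)C)C#C[Si](C)(C)C | intermediate
12 | rac-(7R)-3,6-dimethyl-7-[(3R)-4-methyl-1-(trimethylsilyl)-3-(trimethylsilyloxy)pent-1-yn-3-yl]cyclohepta-2,5-dien-1-one | O=C1C=C(C)CC=C(C)[C@@H]1[C@](O[Si](C)(C)C)(C(C)C)C#C[Si](C)(C)C | intermediate
13 | rac-(7R)-7-[(3R)-1-iodo-4-methyl-3-(trimethylsilyloxy)pent-1-yn-3-yl]-3,6-dimethylcyclohepta-2,5-dien-1-one | O=C1C=C(C)CC=C(C)[C@@H]1[C@](O[Si](C)(C)C)(C(C)C)C#CI | intermediate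
14 | rac-(7R)-7-[(1Z,3R)-1-iodo-4-methyl-3-(trimethylsilyloxy)pent-1-en-3-yl]-3,6-dimethylcyclohepta-2,5-dien-1-one | O=C1C=C(C)CC=C(C)[C@@H]1[C@](O[Si](C)(C)C)(C(C)C)/C=C\I | intermediate
15 | rac-(3S,3aR,8aR)-6,8a-dimethyl-3-(propan-2-yl)-3-(trimethylsilyloxy)-3a,8a-dihydroazulen-4(3H)-one | O=C1C=C(C)C=C[C@]2(C)C=C[C@@](O[Si](C)(C)C)(C(C)C)[C@H]12 | intermediate
16 | rac-(3R,3aR,8aR)-6,8a-dimethyl-3-(propan-2-yl)-3-(trimethylsilyloxy)-2,3,3a,7,8,8a-hexahydroazulen-4(1H)-one | O=C1C=C(C)CC[C@]2(C)CC[C@@](O[Si](C)(C)C)(C(C)C)[C@H]12 | intermediate
17 | rac-(3R,3aS,4R,8aR)-6,8a-dimethyl-3-(propan-2-yl)-3-(trimethylsilyloxy)-1,2,3,3a,4,7,8,8a-octahydroazulen-4-ol | O[C@@H]1C=C(C)CC[C@]2(C)CC[C@@](O[Si](C)(C)C)(C(C)C)[C@H]12 | intermediate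
18 | rac-(3R,3aS,4R,8aR)-6,8a-dimethyl-3-(propan-2-yl)-1,2,3,3a,4,7,8,8a-octahydroazulene-3,4-diol | O[C@@H]1C=C(C)CC[C@]2(C)CC[C@@](O)(C(C)C)[C@H]12 | intermediate
19 | (2S)-2-methoxy-2-phenylacetic acid ((S)-O-methylmandelic acid) | CO[C@H](C(=O)O)c1ccccc1 | starting material
20 | (3R,3aS,4R,8aR)-3-hydroxy-6,8a-dimethyl-3-(propan-2-yl)-1,2,3,3a,4,7,8,8a-octahydroazulen-4-yl (2S)-2-methoxy-2-phenylacetate | CO[C@H](C(=O)O[C@@H]1C=C(C)CC[C@]2(C)CC[C@@](O)(C(C)C)[C@H]12)c1ccccc1 | intermediate
21 | (3R,3aS,4R,8aR)-6,8a-dimethyl-3-(propan-2-yl)-1,2,3,3a,4,7,8,8a-octahydroazulene-3,4-diol (single enantiomer) | O[C@@H]1C=C(C)CC[C@]2(C)CC[C@@](O)(C(C)C)[C@H]12 | intermediate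
22 | isovanillic acid (3-hydroxy-4-methoxybenzoic acid) | COc1ccc(C(=O)O)cc1O | starting material
23 | tert-butyldimethylsilyl 3-(tert-butyldimethylsilyloxy)-4-methoxybenzoate | COc1ccc(C(=O)O[Si](C)(C)C(C)(C)C)cc1O[Si](C)(C)C(C)(C)C | intermediate
24 | 3-(tert-butyldimethylsilyloxy)-4-methoxybenzoic acid | COc1ccc(C(=O)O)cc1O[Si](C)(C)C(C)(C)C | intermediate
25 | (3R,3aS,4R,8aR)-3-hydroxy-6,8a-dimethyl-3-(propan-2-yl)-1,2,3,3a,4,7,8,8a-octahydroazulen-4-yl 3-(tert-butyldimethylsilyloxy)-4-methoxybenzoate | COc1ccc(C(=O)O[C@@H]2C=C(C)CC[C@]3(C)CC[C@@](O)(C(C)C)[C@H]23)cc1O[Si](C)(C)C(C)(C)C | intermediate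
26 | (3R,3aS,4R,8aR)-3-hydroxy-6,8a-dimethyl-3-(propan-2-yl)-1,2,3,3a,4,7,8,8a-octahydroazulen-4-yl 3-hydroxy-4-methoxybenzoate (CNP0210850.1) | COc1ccc(C(=O)O[C@@H]2C=C(C)CC[C@]3(C)CC[C@@](O)(C(C)C)[C@H]23)cc1O | target

## Step count and the least certain steps

Total: 16 steps. Longest linear sequence: 14 steps (steps 1–3, 5–13, 15 and 16, from 2,5-dimethylfuran 1).

**Step 9 (key step).** Insertion into a fully substituted olefin carbon is slow. In that time the carbonate may move the C1=C10 olefin into conjugation with the ketone or epimerise C5, and reduction of the C–I bond may compete. Fallback: a tin-hydride radical cyclisation starting from 14 (Bu3SnH, AIBN, benzene, 80 °C, slow addition) works without base. The C2 alkenyl radical should add to the proximal ring carbon C1 (5-exo, cis-fused for the same geometric reason), and the C10 radical is reduced by the stannane. This gives the cyclopentene enone rac-(3S,3aR,8aR)-6,8a-dimethyl-3-(propan-2-yl)-3-(trimethylsilyloxy)-3,3a,8,8a-tetrahydroazulen-4(7H)-one F1, in which C9–C10 is already saturated. Hydrogenation of its one disubstituted olefin with RhCl(PPh3)3 and H2 returns to the route at 16.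

**Step 5.** The addition of a ketone enolate to a ketone is reversible, so retro-aldol cleavage on warming or during isolation may lower the conversion. Deprotonation at a methyl group instead of the ring methylene, and poor discrimination between the alkynyl and isopropyl groups in the chair transition state, are the other ways this step can fail. Fallback: the aldol addition and the silylation are merged into one operation starting from 6 and 9. The trienolate 10 is formed as before, 9 is added, and the lithium aldolate is captured at −78 °C with Me3SiCl before any proton source is present. The adduct is then never handled as the free β-hydroxy ketone and the route is rejoined at 12; no new compound arises (F0). A minor C4 epimer would be removed by chromatography at the stage of 12.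

**Step 3.** Under hot acid the cross-conjugated dienone may isomerise to the linearly conjugated 2,4-dienone, or dehydration may stop at the hydroxy enone, which closes back to 5 by oxa-Michael addition. Fallback from 5: kinetic ring opening with Me3SiOTf and Et3N (CH2Cl2, 0 °C) followed by a mild acidic work-up gives rac-6-hydroxy-3,6-dimethylcyclohept-2-en-1-one F2. Its tertiary hydroxyl is converted with MeSO2Cl and Et3N into rac-1,4-dimethyl-6-oxocyclohept-4-en-1-yl methanesulfonate F3. DBU eliminates this by an E1cB path through the ketone enolate, so only the conjugated olefin can form, and the route is rejoined at 6.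

**Step 10.** The C2=C3 olefin lies between two fully substituted carbons and may be reduced too slowly by the rhodium catalyst; forcing the conditions risks loss of the C7=C8 olefin. Fallback from 15: exhaustive hydrogenation (H2, Pd/C, EtOAc) gives the saturated ketone 6,8a-dimethyl-3-(propan-2-yl)-3-(trimethylsilyloxy)octahydroazulen-4(1H)-one F4 as a mixture of C8 epimers. Kinetic enolisation on the unhindered C7 side (LiN(i-Pr)2, Me3SiCl, THF, −78 °C) gives the silyl enol ether 6,8a-dimethyl-3-(propan-2-yl)-3,4-bis(trimethylsilyloxy)-1,2,3,3a,6,7,8,8a-octahydroazulene F5. Saegusa–Ito oxidation (Pd(OAc)2, MeCN) re-creates C7=C8 and returns to 16.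

**Step 11.** Facial selectivity in the flexible seven-membered ring may be poor: the angular methyl group on the convex face competes with the C4 substituents on the concave face. Fallback: should the C6 epimer predominate, the rac-(3R,3aS,4S,8aR)-diol F6 is not discarded. Mitsunobu esterification of F6 with acid 19 (PPh3, diisopropyl azodicarboxylate, toluene, 0 °C → rt) inverts C6 and gives the mandelates directly, so that the route is rejoined at 20.

## Further compounds

F1 | step 9 | rac-(3S,3aR,8aR)-6,8a-dimethyl-3-(propan-2-yl)-3-(trimethylsilyloxy)-3,3a,8,8a-tetrahydroazulen-4(7H)-one | O=C1C=C(C)CC[C@]2(C)C=C[C@@](O[Si](C)(C)C)(C(C)C)[C@H]12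
F0 | step 5 | none | none
F2 | step 3 | rac-6-hydroxy-3,6-dimethylcyclohept-2-en-1-one | CC1=CC(=O)CC(C)(O)CC1
F3 | step 3 | rac-1,4-dimethyl-6-oxocyclohept-4-en-1-yl methanesulfonate | CC1=CC(=O)CC(C)(OS(C)(=O)=O)CC1
F4 | step 10 | rac-(3R,3aR,8aR)-6,8a-dimethyl-3-(propan-2-yl)-3-(trimethylsilyloxy)octahydroazulen-4(1H)-one, mixture of C6 epimers (azulene numbering) | O=C1CC(C)CC[C@]2(C)CC[C@@](O[Si](C)(C)C)(C(C)C)[C@H]12
F5 | step 10 | rac-6,8a-dimethyl-3-(propan-2-yl)-3,4-bis(trimethylsilyloxy)-1,2,3,3a,6,7,8,8a-octahydroazulene, core configuration as in 16 | C[Si](C)(C)OC1=CC(C)CC[C@]2(C)CC[C@@](O[Si](C)(C)C)(C(C)C)[C@H]12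
F6 | step 11 | rac-(3R,3aS,4S,8aR)-6,8a-dimethyl-3-(propan-2-yl)-1,2,3,3a,4,7,8,8a-octahydroazulene-3,4-diol | O[C@H]1C=C(C)CC[C@]2(C)CC[C@@](O)(C(C)C)[C@H]12
A1 | alternative 1 | 2-methyl-7-(2-methylcyclopropyl)-5-(triethylsilyloxy)-7-(trimethylsilyloxy)hepta-1,6-diene | C=C(C)CC[C@@H](O[Si](CC)(CC)CC)C=C(O[Si](C)(C)C)C1CC1C
A2 | alternative 1 | cis-fused bicyclic C6 silyl enol ether with C4 triethylsilyloxy group | C[Si](C)(C)OC1=C[C@H](C)CC[C@]2(C)CC[C@@H](O[Si](CC)(CC)CC)[C@H]12
A3 | alternative 2 | cis-1-(trimethylsilyloxy)-1-(ketal-protected 2-methyl-5-oxocyclopent-1-enyl)-2-methyl-2-vinylcyclopropane | C=C[C@]1(C)C[C@]1(O[Si](C)(C)C)C2=C(C)CCC23OCCO3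
A4 | alternative 2 | bicyclic C6 silyl enol ether with C8=C9 olefin and C4 ketal | CC1=CC[C@]2(C)CCC3(OCCO3)C2=C(O[Si](C)(C)C)C1
A5 | alternative 3 | 2-[(3Z)-4-iodo-3-methylbut-3-enyl]-2-methyl-5-(propan-2-yl)-5-(triethylsilyloxy)cyclopentane-1-carbaldehyde | O=C[C@H]1[C@](O[Si](CC)(CC)CC)(C(C)C)CC[C@@]1(C)CC/C(C)=C\I
A6 | alternative 3 | bicyclic C6 allylic alcohol with C4 triethylsilyl ether | O[C@@H]1C=C(C)CC[C@]2(C)CC[C@@](O[Si](CC)(CC)CC)(C(C)C)[C@H]12
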